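## Retrosynthetic overview
1. The ten-membered carbocycle (second ring) is closed last. C3=O is inserted as CO between the Z-vinyl iodide (C4) and the E-vinylstannane (C2) of a seco-precursor.
2. The 8β-tiglate comes from an invertive esterification of the 8α-alcohol.
3. Key disconnection C7–C8: the β-carbon of a 3-(bromomethyl)butenolide is made nucleophilic (allylchromium, a lactone homoenolate or d3 equivalent) and joined to aldehyde carbon C8. This one step unites the halves, sets C7 and C8 from C6, and unveils the α-methylene lactone.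
4. East half (lactone, first ring): crotonaldehyde + propyne (asymmetric alkynylation, C6), trans-hydroalumination/iodination (4Z), 2-(bromomethyl)acrylate ester, ring-closing metathesis.
5. West half: (E)-3-methylpent-2-en-4-yn-1-ol, Sharpless epoxidation (C10), hydride opening, hydrostannation (1E), oxidation. No protecting groups are used.

Assumption: positions follow germacrane numbering (lactone C12–O–C6, tiglate on C8); in step 1 the (R,R)-ligand is taken to give Re-face attack, and the equally available antipode is used if the sense proves opposite.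

## Route

Step 1
Reactants: 1 (E)-but-2-enal (crotonaldehyde); 2 propyne
Product: 4 (2E,4S)-hept-2-en-5-yn-4-ol, via methyl(prop-1-ynyl)zinc 3 (not isolated)
Conditions: Me2Zn (2.5 equiv), (R,R)-ProPhenol (10 mol %), Ph3P=O (20 mol %), propyne (3 equiv), toluene, 0 to 4 °C; aqueous work-up
Reagents that add atoms: none
Why: Catalytic asymmetric alkynylation with a dinuclear zinc–ProPhenol catalyst, in which the chiral zinc alkoxide binds the enal (the best substrate class for this addition) and delivers acetylide 3 to the Re face, setting the C6 carbinol (S here, R in the target only because the priorities change).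

Step 2
Reactants: 4 (2E,4S)-hept-2-en-5-yn-4-ol
Product: 6 (2E,4S,5Z)-6-iodohepta-2,5-dien-4-ol, via cyclic sodium vinylalanate 5 (not isolated)
Conditions: NaAlH2(OCH2CH2OMe)2 (1.5 equiv), THF, 0 °C to rt; then I2, THF, −78 °C; aqueous work-up
Reagents that add atoms: iodine II
Why: Hydroxyl-directed trans-hydroalumination of a propargylic alcohol followed by iodinolysis places aluminium, then iodine, on the distal alkyne carbon cis to the carbinol, which fixes the future 4Z geometry while the isolated propenyl group and C6 are untouched.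

Step 3
Reactants: 6 (2E,4S,5Z)-6-iodohepta-2,5-dien-4-ol; 7 2-(bromomethyl)acrylic acid
Product: 8 (2E,4S,5Z)-6-iodohepta-2,5-dien-4-yl 2-(bromomethyl)acrylate
Conditions: DCC (1.2 equiv), DMAP (5 mol %), CH2Cl2, 0 °C
Reagents that add atoms: none
Why: Steglich esterification acylates at oxygen with retention at C6, and low temperature with little DMAP keeps the allylic bromide intact.

Step 4
Reactants: 8 (2E,4S,5Z)-6-iodohepta-2,5-dien-4-yl 2-(bromomethyl)acrylate
Product: 9 (5S)-3-(bromomethyl)-5-[(Z)-2-iodoprop-1-enyl]furan-2(5H)-one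
Conditions: second-generation Grubbs catalyst (5 mol %), CH2Cl2 (5 mM), reflux
Reagents that add atoms: none
Why: Ring-closing metathesis engages the propenyl group and closes onto the 1,1-disubstituted acrylate to give the butenolide with loss of propene, while the iodo-substituted trisubstituted alkene is inert and C6 is untouched.

Step 5
Reactants: 10 (E)-3-methylpent-2-en-4-yn-1-ol
Product: 11 [(2S,3S)-3-ethynyl-3-methyloxiran-2-yl]methanol
Conditions: Ti(OiPr)4 (10 mol %), L-(+)-diethyl tartrate (12 mol %), t-BuOOH (2 equiv), 4 Å MS, CH2Cl2, −20 °C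
Reagents that add atoms: tert-butyl hydroperoxide CC(C)(C)OO
Why: Katsuki–Sharpless asymmetric epoxidation with L-(+)-tartrate delivers oxygen to the bottom face in the usual mnemonic (the same sense as geraniol to its 2S,3S-epoxide), which sets the C10–O bond of the target.

Step 6
Reactants: 11 [(2S,3S)-3-ethynyl-3-methyloxiran-2-yl]methanol
Product: 12 (3R)-3-methylpent-4-yne-1,3-diol
Conditions: NaAlH2(OCH2CH2OMe)2 (2.5 equiv), THF, −20 to 0 °C; aqueous work-up
Reagents that add atoms: none
Why: In this hydroxyl-directed reductive opening of a 2,3-epoxy alcohol, the alkoxide-bound aluminium hydride delivers hydride to the less substituted C9 to give the 1,3-diol, so the C10–O bond (10R) is retained and the terminal alkyne is shielded as its aluminium acetylide at low temperature.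

Step 7
Reactants: 12 (3R)-3-methylpent-4-yne-1,3-diol
Product: 13 (3R,4E)-3-methyl-5-(tributylstannyl)pent-4-ene-1,3-diol
Conditions: Bu3SnH (1.2 equiv), PdCl2(PPh3)2 (2 mol %), THF, 0 °C
Reagents that add atoms: tributyltin hydride CCCC[SnH](CCCC)CCCC
Why: In this palladium-catalysed syn-hydrostannation the bulky tertiary carbinol steers tin to the terminal carbon, giving the E-vinylstannane that carries the future 1E geometry.

Step 8
Reactants: 13 (3R,4E)-3-methyl-5-(tributylstannyl)pent-4-ene-1,3-diol
Product: 14 (3R,4E)-3-hydroxy-3-methyl-5-(tributylstannyl)pent-4-enal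
Conditions: Dess–Martin periodinane (1.2 equiv), NaHCO3, CH2Cl2, 0 °C; used at once
Reagents that add atoms: none
Why: In the Dess–Martin oxidation only the primary alcohol can react, and the buffered non-basic medium avoids protodestannylation, retro-aldol cleavage and dehydration of the β-hydroxy aldehyde.

Step 9 (key step)
Reactants: 9 (5S)-3-(bromomethyl)-5-[(Z)-2-iodoprop-1-enyl]furan-2(5H)-one; 14 (3R,4E)-3-hydroxy-3-methyl-5-(tributylstannyl)pent-4-enal
Product: 16 (4R,5S)-4-[(1S,3R,4E)-1,3-dihydroxy-3-methyl-5-(tributylstannyl)pent-4-enyl]-5-[(Z)-2-iodoprop-1-enyl]-3-methylidenedihydrofuran-2(3H)-one, via allylchromium dichloride 15 (not isolated)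
Conditions: CrCl2 (3 equiv, nickel-free), 14 (1.2 equiv), THF, 0 °C to rt, slow addition of 9; pH 7 buffer quench
Reagents that add atoms: none
Why: In this Nozaki–Hiyama allylation with polarity reversal, divalent chromium converts the bromide into 15, whose nucleophilic γ-carbon is the normally electrophilic butenolide β-carbon C7, and this attacks aldehyde carbon C8 through a chair Zimmerman–Traxler transition state on the face anti to the C6 side chain (6,7-trans), with the ring-locked E-allyl geometry giving the 7,8-anti (8S) alcohol and the exocyclic C11=C13 bond, while the in-plane C6–O bond cannot overlap with the allyl π-system and so resists 1,4-elimination, and vinyl iodide, stannane and free tertiary alcohol are all tolerated.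

Step 10
Reactants: 16 the 8S-alcohol from step 9; 17 tiglic acid [(E)-2-methylbut-2-enoic acid]
Product: 18 (1R,3R,4E)-3-hydroxy-1-{(2S,3R)-2-[(Z)-2-iodoprop-1-enyl]-4-methylidene-5-oxotetrahydrofuran-3-yl}-3-methyl-5-(tributylstannyl)pent-4-enyl (E)-2-methylbut-2-enoate
Conditions: PPh3 (3 equiv) and DIAD (3 equiv) premixed, then 17 (3 equiv) and 16, toluene, 0 °C to rt
Reagents that add atoms: none
Why: In the Mitsunobu esterification, SN2 displacement of the C8 oxyphosphonium by tiglate inverts 8S to the required 8R, the tertiary C10 alcohol cannot be activated, preforming the betaine keeps free phosphine away from the α-methylene lactone, and the neutral medium preserves the E-tiglate.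

Step 11
Reactants: 18 the seco iodide–stannane tiglate from step 10
Product: 20 eupaheliangolide A, via acylpalladium iodide 19 (not isolated)
Conditions: Pd2(dba)3 (10 mol %), AsPh3 (40 mol %), CO (3 atm), DMF–THF, 1 mM by syringe pump, 45 °C
Reagents that add atoms: carbon monoxide [C-]#[O+]
Why: In the carbonylative Stille macrocyclisation, zerovalent palladium inserts into the Z-vinyl iodide with retention, CO insertion (made fast by the CO pressure) gives 19, and intramolecular transmetalation and reductive elimination with the E-vinylstannane (retention) create C3=O and the 1E,4Z-dienone and close the ten-membered ring without touching any stereocentre.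

## Compound list
1 | (E)-but-2-enal (crotonaldehyde) | C/C=C/C=O | starting material
2 | propyne | CC#C | starting material
3 | methyl(prop-1-ynyl)zinc | C[Zn]C#CC | intermediate
4 | (2E,4S)-hept-2-en-5-yn-4-ol | C/C=C/[C@H](O)C#CC | intermediate
5 | sodium (5S)-2,2-bis(2-methoxyethoxy)-3-methyl-5-[(E)-prop-1-enyl]-2,5-dihydro-1,2-oxaaluminol-2-uide (cyclic vinylalanate, Al on C4 cis to C6) | C/C=C/[C@H]1C=C(C)[Al-](OCCOC)(OCCOC)O1.[Na+] | intermediate
6 | (2E,4S,5Z)-6-iodohepta-2,5-dien-4-ol | C/C=C/[C@H](O)/C=C(/C)I | intermediate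
7 | 2-(bromomethyl)acrylic acid | C=C(CBr)C(=O)O | starting material
8 | (2E,4S,5Z)-6-iodohepta-2,5-dien-4-yl 2-(bromomethyl)acrylate | C/C=C/[C@H](OC(=O)C(=C)CBr)/C=C(/C)I | intermediate
9 | (5S)-3-(bromomethyl)-5-[(Z)-2-iodoprop-1-enyl]furan-2(5H)-one | BrCC1=C[C@H](OC1=O)/C=C(/C)I | intermediate
10 | (E)-3-methylpent-2-en-4-yn-1-ol | C#C/C(C)=C/CO | starting material
11 | [(2S,3S)-3-ethynyl-3-methyloxiran-2-yl]methanol | C#C[C@]1(C)O[C@H]1CO | intermediate
12 | (3R)-3-methylpent-4-yne-1,3-diol | C#C[C@](C)(O)CCO | intermediate
13 | (3R,4E)-3-methyl-5-(tributylstannyl)pent-4-ene-1,3-diol | CCCC[Sn](CCCC)(CCCC)/C=C/[C@](C)(O)CCO | intermediate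
14 | (3R,4E)-3-hydroxy-3-methyl-5-(tributylstannyl)pent-4-enal | CCCC[Sn](CCCC)(CCCC)/C=C/[C@](C)(O)CC=O | intermediate
15 | {(5S)-5-[(Z)-2-iodoprop-1-enyl]-2-oxo-2,5-dihydrofuran-3-yl}methylchromium dichloride (solvent ligands omitted) | Cl[Cr](Cl)CC1=C[C@H](OC1=O)/C=C(/C)I | intermediate
16 | (4R,5S)-4-[(1S,3R,4E)-1,3-dihydroxy-3-methyl-5-(tributylstannyl)pent-4-enyl]-5-[(Z)-2-iodoprop-1-enyl]-3-methylidenedihydrofuran-2(3H)-one (6,7-trans, 8α-OH) | C=C1C(=O)O[C@H](/C=C(/C)I)[C@H]1[C@@H](O)C[C@@](C)(O)/C=C/[Sn](CCCC)(CCCC)CCCC | intermediate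
17 | tiglic acid, (E)-2-methylbut-2-enoic acid | C/C=C(\C)C(=O)O | starting material
18 | (1R,3R,4E)-3-hydroxy-1-{(2S,3R)-2-[(Z)-2-iodoprop-1-enyl]-4-methylidene-5-oxotetrahydrofuran-3-yl}-3-methyl-5-(tributylstannyl)pent-4-enyl (E)-2-methylbut-2-enoate (8β-tiglate) | C=C1C(=O)O[C@H](/C=C(/C)I)[C@H]1[C@H](OC(=O)/C(C)=C/C)C[C@@](C)(O)/C=C/[Sn](CCCC)(CCCC)CCCC | intermediate
19 | acylpalladium iodide from 18 (Pd–C3(=O)–C4, ligands omitted) | C=C1C(=O)O[C@H](/C=C(/C)C(=O)[Pd]I)[C@H]1[C@H](OC(=O)/C(C)=C/C)C[C@@](C)(O)/C=C/[Sn](CCCC)(CCCC)CCCC | intermediate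
20 | eupaheliangolide A, (6R,7R,8R,10R)-10-hydroxy-3-oxo-8-tigloyloxygermacra-1E,4Z,11(13)-trien-12,6-olide | C=C1C(=O)O[C@@H]2/C=C(/C)C(=O)/C=C/[C@](C)(O)C[C@@H](OC(=O)/C(C)=C/C)[C@@H]12 | target

## Step count and risks
Total steps: 11. Longest linear sequence: 7 (steps 1–4, then 9–11). The west half takes 4 steps (5–8).

**Macrocyclisation (step 11).** A ten-membered ring is closed through an acylpalladium. The threats are oligomerisation, CO-free coupling, Heck-type capture of the vinylpalladium by the α-methylene lactone, and ionisation of the allylic C6–O bond.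
- The fallback closes the ring by metathesis at C1=C2 instead. It sets out from 18.
- Protodestannylation (AcOH, CH2Cl2) gives the terminal vinyl carbinol F1.
- Intermolecular carbonylative Stille coupling of its vinyl iodide with tributyl(vinyl)stannane (PdCl2(MeCN)2, CO, DMF) gives the divinyl ketone F2.
- Ring-closing metathesis with the second-generation Hoveyda–Grubbs catalyst at high dilution in warm toluene, under equilibrating conditions that favour the E-enone, comes back to the route at 20.

**Invertive esterification (step 10).** C8 is flanked by a ring methine and a neopentyl-type CH2, and tiglic acid is a weak Mitsunobu acid. Elimination or no reaction is therefore possible.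
- The fallback separates activation from displacement and uses no phosphine. It sets out from 16.
- Selective sulfonylation of the secondary alcohol (ClCH2SO2Cl, pyridine, 0 °C) gives the C8 chloromethanesulfonate F3.
- Caesium tiglate (17, Cs2CO3, 18-crown-6, toluene) displaces it with inversion and comes back to the route at 18.

**Key coupling (step 9).** The β-hydroxy aldehyde 14 can undergo retro-aldol cleavage. The trivalent chromium alkoxide could translactonise to the 12,8-olide. The reducing metal could attack the vinyl iodide or trigger ring-opening elimination.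
- The fallback replaces in-situ reductive metalation with an isolable boron d3 reagent that is neither reducing nor basic. It sets out from 8.
- Borylcopper substitution (B2pin2, CuCl, KOAc, DMF, rt) gives the 2-(pinacolborylmethyl)acrylate F4. The SN2 and SN2' pathways are degenerate at this stage.
- Ring-closing metathesis gives the 3-(pinacolborylmethyl)butenolide F5.
- Allylboration of 14 (cat. Sc(OTf)3, toluene, 0 °C to rt) passes through the same closed chair, anti to the C6 substituent. After aqueous work-up it comes back to the route at 16.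

## Further compounds
F1 | step 11 | (1R,3R)-3-hydroxy-1-{(2S,3R)-2-[(Z)-2-iodoprop-1-enyl]-4-methylidene-5-oxotetrahydrofuran-3-yl}-3-methylpent-4-enyl tiglate | C=C1C(=O)O[C@H](/C=C(/C)I)[C@H]1[C@H](OC(=O)/C(C)=C/C)C[C@@](C)(O)C=C
F2 | step 11 | (1R,3R)-3-hydroxy-3-methyl-1-{(2R,3R)-2-[(Z)-2-methyl-3-oxopenta-1,4-dienyl]-4-methylidene-5-oxotetrahydrofuran-3-yl}pent-4-enyl tiglate | C=C1C(=O)O[C@H](/C=C(/C)C(=O)C=C)[C@H]1[C@H](OC(=O)/C(C)=C/C)C[C@@](C)(O)C=C
F3 | step 10 | C8 (1S) chloromethanesulfonate of 16 | C=C1C(=O)O[C@H](/C=C(/C)I)[C@H]1[C@@H](OS(=O)(=O)CCl)C[C@@](C)(O)/C=C/[Sn](CCCC)(CCCC)CCCC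
F4 | step 9 | (2E,4S,5Z)-6-iodohepta-2,5-dien-4-yl 2-[(4,4,5,5-tetramethyl-1,3,2-dioxaborolan-2-yl)methyl]acrylate | C/C=C/[C@H](OC(=O)C(=C)CB1OC(C)(C)C(C)(C)O1)/C=C(/C)I
F5 | step 9 | (5S)-5-[(Z)-2-iodoprop-1-enyl]-3-[(4,4,5,5-tetramethyl-1,3,2-dioxaborolan-2-yl)methyl]furan-2(5H)-one | CC1(C)OB(CC2=C[C@H](OC2=O)/C=C(/C)I)OC1(C)C
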